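The 21-membered ring is opened at the benzylic bond between the terminal CH2 of the C14 chain and C-3 of hydroquinone ring B (the carbon ortho to its C-2 hydroxyl). The key step, a one-pot 9-BBN hydroboration/intramolecular B-alkyl Suzuki–Miyaura coupling, converts a terminal vinyl group into that CH2 and bonds it to the brominated ring B carbon, closing the macrocycle. It exploits the unbranched, unfunctionalised polymethylene bridge and the 1,3-relationship of the ether carbon and the alkylated carbon of ring B, which both flank C-2 and so derive from one symmetrical dibromide. The precursor is an open bromo diaryl ether carrying a tetradec-13-enyl chain on resorcinol ring A; tetradeca-1,13-diene supplies all fourteen chain carbons.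

Key step: step 4

Remark on the chemistry: the target has no stereocentre. Ring A is the 5-alkylresorcinol ring; ring B is numbered C-1 (aryloxy), C-2 (OH), C-3 (chain), C-5 (OH). Compounds 1, 3, 4 and 5 are assumed to be purchased.

Step 1
Reactants: 1 2,6-dibromo-4-methoxyphenol
Product: 2 1,3-dibromo-2,5-dimethoxybenzene
Conditions: MeI, K2CO3, DMF, rt
Reagents that add atoms: iodomethane, CI
Why: Williamson O-methylation, in which the acidic 2,6-dibromophenol is deprotonated by K2CO3 and the small electrophile MeI alkylates the phenoxide despite the two ortho bromines.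

Step 2
Reactants: 3 3-bromo-5-methoxyphenol; 4 tetradeca-1,13-diene; 5 9-borabicyclo[3.3.1]nonane (9-BBN)
Product: 7 3-methoxy-5-(tetradec-13-en-1-yl)phenol, via B-(tetradec-13-en-1-yl)-9-borabicyclo[3.3.1]nonane 6 (not isolated)
Conditions: 4 (5 equiv), 5 (0.5 M in THF), THF, 0 °C to rt; then 3, Pd(dppf)Cl2 (5 mol%), aq. K3PO4, DMF, 60 °C
Reagents that add atoms: none
Why: Anti-Markovnikov hydroboration of one terminal alkene (the excess of diene suppresses double hydroboration) should give the primary alkylborane, which undergoes B-alkyl Suzuki–Miyaura coupling at the unhindered C–Br bond of 3, the free phenol being carried through as its phenoxide.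

Step 3
Reactants: 7 3-methoxy-5-(tetradec-13-en-1-yl)phenol; 2 1,3-dibromo-2,5-dimethoxybenzene (3 equiv)
Product: 8 1-bromo-2,5-dimethoxy-3-[3-methoxy-5-(tetradec-13-en-1-yl)phenoxy]benzene
Conditions: CuI (10 mol%), picolinic acid (20 mol%), K3PO4, DMSO, 90 °C
Reagents that add atoms: none
Why: Ullmann-type copper-catalysed C–O coupling, in which the two C–Br bonds of symmetrical 2 are equivalent so that either gives the same mono-ether, the excess of 2 suppresses double arylation, and the terminal alkene and the second C–Br bond are inert.

Step 4
Reactants: 8 1-bromo-2,5-dimethoxy-3-[3-methoxy-5-(tetradec-13-en-1-yl)phenoxy]benzene; 5 9-borabicyclo[3.3.1]nonane (9-BBN)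
Product: 10 tri-O-methyl ether of the target macrocycle, via B-{14-[3-(3-bromo-2,5-dimethoxyphenoxy)-5-methoxyphenyl]tetradecyl}-9-borabicyclo[3.3.1]nonane 9 (not isolated)
Conditions: 5 (0.5 M in THF, 1.5 equiv), THF, 0 °C to rt; then syringe-pump addition over 12 h to Pd(OAc)2 (10 mol%), SPhos (20 mol%), aq. K3PO4, THF/H2O, 65 °C, final concentration 2 mM
Reagents that add atoms: none
Why: 9-BBN adds across the terminal alkene of 8 with anti-Markovnikov regioselectivity to give the primary alkylborane 9, placing boron on the carbon that becomes the benzylic CH2. Zerovalent palladium (from Pd(OAc)2 and SPhos) then inserts into the only C–Br bond, at C-3 of ring B, the hydroxide-activated borane transfers its primary alkyl group to divalent palladium, and reductive elimination forms the aryl–CH2 bond. The closest known reaction type is the B-alkyl Suzuki–Miyaura macrocyclisation used to close large carbocycles and cyclophanes. The single ring formed is the 21-membered macrocycle, closed end-to-end through a 22-membered aryl(alkyl)palladium intermediate, and no stereocentre is created. The step needs ring closure to beat intermolecular coupling and β-hydride elimination, which slow addition of 9 into dilute catalyst, the strain-free 14-carbon tether between two meta-linked rings, and the bulky electron-rich SPhos ligand (fast oxidative addition at the ortho-methoxy bromide and fast reductive elimination) should secure. Only the primary alkyl group migrates from boron because the secondary B–C bonds of the bicyclic 9-BBN cage transmetalate far more slowly.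

Step 5
Reactants: 10 tri-O-methyl ether of the target macrocycle
Product: 11 target macrocycle (CNP0393720.0)
Conditions: BBr3 (6 equiv), CH2Cl2, −78 °C to rt; then H2O, 0 °C, degassed work-up
Reagents that add atoms: none
Why: Lewis-acid ether cleavage, in which BBr3 coordinates each methoxy oxygen and bromide removes the methyl group by SN2, while the diaryl ether has no sp3 C–O carbon and should survive, hydrolysis then releasing the three phenols.

Compound list
1 | 2,6-dibromo-4-methoxyphenol | COc1cc(Br)c(O)c(Br)c1 | starting material
2 | 1,3-dibromo-2,5-dimethoxybenzene | COc1cc(Br)c(OC)c(Br)c1 | intermediate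
3 | 3-bromo-5-methoxyphenol | COc1cc(O)cc(Br)c1 | starting material
4 | tetradeca-1,13-diene | C=CCCCCCCCCCCCC=C | starting material
5 | 9-borabicyclo[3.3.1]nonane (9-BBN, used as THF solution) | B1C2CCCC1CCC2 | starting material
6 | B-(tetradec-13-en-1-yl)-9-borabicyclo[3.3.1]nonane | C=CCCCCCCCCCCCCB1C2CCCC1CCC2 | intermediate
7 | 3-methoxy-5-(tetradec-13-en-1-yl)phenol | COc1cc(O)cc(CCCCCCCCCCCCC=C)c1 | intermediate
8 | 1-bromo-2,5-dimethoxy-3-[3-methoxy-5-(tetradec-13-en-1-yl)phenoxy]benzene | COc1cc(Br)c(OC)c(Oc2cc(OC)cc(CCCCCCCCCCCCC=C)c2)c1 | intermediate
9 | B-{14-[3-(3-bromo-2,5-dimethoxyphenoxy)-5-methoxyphenyl]tetradecyl}-9-borabicyclo[3.3.1]nonane | COc1cc(Br)c(OC)c(Oc2cc(OC)cc(CCCCCCCCCCCCCCB3C4CCCC3CCC4)c2)c1 | intermediate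
10 | tri-O-methyl ether of the target: 21-membered macrocycle in which ring A (1-methoxy, 3-aryloxy, 5-alkyl) and ring B (2,5-dimethoxy, 1-aryloxy, 3-alkyl) are joined by the ether oxygen and an unbranched (CH2)14 chain | COc1cc2cc(c1)Oc1cc(OC)cc(c1OC)CCCCCCCCCCCCCC2 | intermediate
11 | target macrocycle: ring A a 5-alkylresorcinol mono-aryl ether, ring B a 2-hydroxy-5-hydroxy-1-aryloxy-3-alkylbenzene (hydroquinone), joined by the ether oxygen and an unbranched (CH2)14 chain | Oc1cc2cc(c1)Oc1cc(O)cc(c1O)CCCCCCCCCCCCCC2 | target

Total step count: 5. Longest linear sequence: 4 steps (steps 2, 3, 4, 5 from 3 and 4; equally steps 1, 3, 4, 5 from 1).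

Steps most likely to fail

1. Step 4. Intermolecular coupling may outrun ring closure and give oligomers, and slow oxidative addition at the hindered, electron-rich C–Br bond may leave time for protodeboronation or β-hydride elimination. The fallback closes the ring by olefin metathesis instead. It sets out from 8: Suzuki vinylation with potassium vinyltrifluoroborate (Pd(dppf)Cl2, Cs2CO3, THF/H2O, 80 °C) should give the styrene 2,5-dimethoxy-1-[3-methoxy-5-(tetradec-13-en-1-yl)phenoxy]-3-vinylbenzene F1. Ring-closing metathesis with second-generation Grubbs catalyst (CH2Cl2, 40 °C, 1 mM) should give the 21-membered macrocyclic aryl alkene F2 as an E/Z mixture with loss of ethene. Hydrogenation (H2, Pd/C, EtOAc, rt) removes the alkene geometry and comes back to the route at 10.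

2. Step 3. C–O coupling at the ortho-methoxy, electron-rich bromide may be sluggish, and a second arylation of the product may compete. The fallback is an oxidative Chan–Lam coupling. It sets out from 2: mono bromine–lithium exchange (n-BuLi, THF, −78 °C), quench with B(OiPr)3 and aqueous HCl should give (3-bromo-2,5-dimethoxyphenyl)boronic acid F3. Coupling of F3 with phenol 7 (Cu(OAc)2, pyridine, 4 Å molecular sieves, CH2Cl2, air, rt) leaves the C–Br bond untouched and comes back to the route at 8.

3. Step 2. The free phenol may interfere, by quenching the borane or by slowing oxidative addition once it is a phenoxide, and over-hydroboration of the diene lowers the amount of mono-borane. The fallback moves the phenol unmasking after the coupling. It sets out from 4 and 5: borane 6 is made as before and coupled under the same conditions with commercial 1-bromo-3,5-dimethoxybenzene (COc1cc(OC)cc(Br)c1) to give 1,3-dimethoxy-5-(tetradec-13-en-1-yl)benzene F4. Mono-demethylation with NaSEt (DMF, 130 °C) should stop at the mono-phenoxide, which resists a second thiolate attack, and comes back to the route at 7.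

Further compounds
F1 | step 4 | 2,5-dimethoxy-1-[3-methoxy-5-(tetradec-13-en-1-yl)phenoxy]-3-vinylbenzene | COc1cc(C=C)c(OC)c(Oc2cc(OC)cc(CCCCCCCCCCCCC=C)c2)c1
F2 | step 4 | macrocyclic aryl alkene (E/Z mixture): tri-O-methyl macrocycle 10 with a double bond between the two chain carbons nearest ring B | COc1cc2cc(c1)Oc1cc(OC)cc(c1OC)C=CCCCCCCCCCCCC2
F3 | step 3 | (3-bromo-2,5-dimethoxyphenyl)boronic acid | COc1cc(Br)c(OC)c(B(O)O)c1
F4 | step 2 | 1,3-dimethoxy-5-(tetradec-13-en-1-yl)benzene | COc1cc(OC)cc(CCCCCCCCCCCCC=C)c1
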